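## Retrosynthetic overview

- **Feature.** In the cis-fused hexahydrocyclopenta[c]isoxazole the C3a–C4 bond is alpha to C3. With C3 raised to a lactone carbonyl, C3a becomes an enolate carbon. The carbocycle (C3a, C4, C5, C6, C6a) can then be closed onto an isoxazolidin-5-one ring (N1, O2, C3, C3a, C6a) made beforehand.
- 24 ⇒ hemiketal 22 (C3–H from a silane on the convex face) ⇒ bicyclic lactone 16 + 8-(pyridin-3-yl)octyl Grignard reagent 20 (C3–chain bond, relayed through a Weinreb amide).
- 16 ⇒ monocyclic (3R)-3-(3-chloropropyl)isoxazolidin-5-one 14 (C3a–C4 by enolate cycloalkylation; C3a follows from C6a).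
- 14 ⇒ (E)-6-chlorohexenoyl pyrazole 5 + N-[12-(pyridin-3-yl)dodecyl]hydroxylamine 12 (N1–C6a and O2–C3 by asymmetric aza-Michael addition and lactonisation; sets C6a).
- Ring order: isoxazolidinone first, cyclopentane second. Both pyridylalkyl chains come from 3-bromopyridine by B-alkyl Suzuki–Miyaura coupling.

Key step: step 7

Assumption: the ligand antipode in step 6 is chosen by trial to direct nitrogen to the Re face of the beta-carbon of 5; induction in this catalyst family depends on nucleophile and temperature, so the sign is checked on the first batch of 14 (both ligand antipodes are commercial).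

## Route

Step 1
Reactants: 1 5-chloropent-1-ene; 2 acrylic acid
Product: 3 (E)-6-chlorohex-2-enoic acid
Conditions: second-generation Hoveyda–Grubbs catalyst (2 mol %), 2 (2 equiv), CH2Cl2, 40 °C
Reagents that add atoms: none
Why: Olefin cross-metathesis of a readily homodimerising terminal alkene with an electron-poor acrylic partner favours the cross product, equilibrates to the E-enoic acid, and leaves the primary chloride and the acid untouched.

Step 2
Reactants: 3 (E)-6-chlorohex-2-enoic acid; 4 3,5-dimethylpyrazole
Product: 5 (E)-6-chloro-1-(3,5-dimethyl-1H-pyrazol-1-yl)hex-2-en-1-one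
Conditions: DCC, DMAP (10 mol %), CH2Cl2, 0 °C → rt
Reagents that add atoms: none
Why: Steglich-type carbodiimide coupling acylates the pyrazole nitrogen under near-neutral conditions, which avoids the ketene-mediated deconjugation that an enoyl chloride and an amine base can cause.

Step 3
Reactants: 6 dodec-11-en-1-ol; 7 3-bromopyridine
Product: 9 12-(pyridin-3-yl)dodecan-1-ol, via bis-boryl intermediate 8 (not isolated)
Conditions: 9-BBN-H (2.2 equiv), THF, 0 °C → rt; then 7, PdCl2(dppf) (3 mol %), K2CO3, DMF/H2O, 50 °C
Reagents that add atoms: none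
Why: Anti-Markovnikov hydroboration followed by B-alkyl Suzuki–Miyaura coupling joins the terminal carbon to C3 of the pyridine; the second equivalent of borane is taken up by the hydroxyl group as a borinate that the aqueous base hydrolyses.

Step 4
Reactants: 9 12-(pyridin-3-yl)dodecan-1-ol; 10 tert-butyl N-[(tert-butoxycarbonyl)oxy]carbamate
Product: 11 tert-butyl N-[(tert-butoxycarbonyl)oxy]-N-[12-(pyridin-3-yl)dodecyl]carbamate
Conditions: PPh3, DIAD, THF, 0 °C → rt
Reagents that add atoms: none
Why: Mitsunobu N-alkylation works because the N–H of the doubly acylated hydroxylamine is acidic enough, and the two Boc groups rule out O-alkylation and double alkylation.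

Step 5
Reactants: 11 tert-butyl N-[(tert-butoxycarbonyl)oxy]-N-[12-(pyridin-3-yl)dodecyl]carbamate
Product: 12 N-[12-(pyridin-3-yl)dodecyl]hydroxylamine
Conditions: TFA/CH2Cl2 1:2, 0 °C → rt; aq K2CO3; used at once under argon
Reagents that add atoms: none
Why: Acidolysis removes the carbamate and the carbonate Boc groups together as isobutene and CO2 without touching the N–O bond, and basification frees the hydroxylamine.

Step 6
Reactants: 5 (E)-6-chloro-1-(3,5-dimethyl-1H-pyrazol-1-yl)hex-2-en-1-one; 12 N-[12-(pyridin-3-yl)dodecyl]hydroxylamine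
Product: 14 (3R)-3-(3-chloropropyl)-2-[12-(pyridin-3-yl)dodecyl]isoxazolidin-5-one, via open aza-Michael adduct 13 (not isolated)
Conditions: MgBr2·OEt2 (1.1 equiv), cis,cis-2,2'-(cyclopropane-1,1-diyl)bis(3a,8a-dihydro-8H-indeno[1,2-d]oxazole) (1.15 equiv; whichever enantiomer gives the 3R product), CH2Cl2, rt; 5, −60 °C; 12 added over 2 h, held at −60 °C to full conversion, then rt
Reagents that add atoms: none
Why: This is a chiral Lewis acid-promoted aza-Michael addition of an N-alkylhydroxylamine to a chelating beta-alkyl enoyl pyrazole followed by spontaneous lactonisation with loss of the pyrazole, in which two-point binding of 5 (carbonyl O and pyrazole N2) to the C2-symmetric magnesium bis(oxazoline) fixes the s-cis rotamer and shields one face so that nitrogen adds to the Re face of the beta-carbon and sets C6a as R, a full equivalent of the complex being used because the pyridine of 12 competes for divalent magnesium.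

Step 7
Reactants: 14 (3R)-3-(3-chloropropyl)-2-[12-(pyridin-3-yl)dodecyl]isoxazolidin-5-one
Product: 16 (3aS,6aR)-1-[12-(pyridin-3-yl)dodecyl]hexahydro-3H-cyclopenta[c]isoxazol-3-one, via lithium enolate 15 (not isolated)
Conditions: LiN(SiMe3)2 (1.15 equiv), THF (0.02 M), −78 °C, 30 min; DMPU (5 equiv), −78 → 0 °C
Reagents that add atoms: none
Why: LiN(SiMe3)2 removes a proton from the ring CH2 next to the carbonyl (the future C3a) to give lactone enolate 15, whose carbon displaces the primary chloride at the end of the C6a side chain in an SN2 step that forms C3a–C4. The closest known reaction types are the C-alkylation of isoxazolidin-5-one lithium enolates with alkyl halides and the cycloalkylation of ester and lactone enolates by omega-haloalkyl chains. The cyclopentane (C3a, C4, C5, C6, C6a) closes in a 5-(enolexo)-exo-tet mode, which is favoured by the Baldwin rules for enolates. C3a is controlled by C6a, because the three-carbon tether reaches only the enolate face on which it stands and a trans-fused bicyclo[3.3.0] lactone is too strained, so 6aR gives 3aS and later enolisation cannot change it. The step needs C- over O-alkylation, secured because O-attack would require a seven-membered ring, and it needs closure to outrun fragmentation of the enolate, helped because the C6a–N bond lies near the nodal plane of the ring enolate and any ketene-type loss of the tethered aminoxide is reversible. The chloride is kept as leaving group because it resists the pyridine and the hydroxylamine nitrogen up to this point, and DMPU raises the enolate reactivity so that closure should occur at or below 0 °C.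

Step 8
Reactants: 17 8-chlorooct-1-ene; 7 3-bromopyridine
Product: 19 3-(8-chlorooctyl)pyridine, via B-alkyl borane 18 (not isolated)
Conditions: 9-BBN-H (1.1 equiv), THF, 0 °C → rt; then 7, PdCl2(dppf) (3 mol %), K2CO3, DMF/H2O, 50 °C
Reagents that add atoms: none
Why: Hydroboration and B-alkyl Suzuki–Miyaura coupling as in step 3; the primary alkyl chloride does not add oxidatively to zerovalent palladium under these conditions and is too poor an electrophile to quaternise the pyridine.

Step 9
Reactants: 16 (3aS,6aR)-1-[12-(pyridin-3-yl)dodecyl]hexahydro-3H-cyclopenta[c]isoxazol-3-one; 19 3-(8-chlorooctyl)pyridine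
Product: 22 (3aS,6aR)-3-[8-(pyridin-3-yl)octyl]-1-[12-(pyridin-3-yl)dodecyl]hexahydro-1H-cyclopenta[c]isoxazol-3-ol (both configurations at C3; in equilibrium with the open keto-hydroxylamine), via Grignard reagent 20 (not isolated), via Weinreb amide magnesium salt 21 (not isolated)
Conditions: (a) 19, Mg turnings, BrCH2CH2Br (cat.), THF, 60 °C; (b) MeNH(OMe)·HCl (1.5 equiv), i-PrMgCl (3.0 equiv), THF, −20 °C, then 16, −20 → 0 °C; (c) 20 (1.8 equiv), 0 °C → rt; aq NH4Cl; used crude
Reagents that add atoms: none
Why: This is a one-flask Weinreb ketone synthesis in which the O-acylhydroxylamine-type lactone is opened by Me(MeO)NMgCl to amide 21, the chelated adduct of 21 with 20 lasts until the quench and so excludes the second addition that direct attack on the lactone would risk through easy loss of the aminoxide, the unactivated pyridines are inert to the alkylmagnesium chloride, and on work-up the cis keto-hydroxylamine closes to hemiketal 22 with C3a and C6a untouched.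

Step 10
Reactants: 22 (3aS,6aR)-3-[8-(pyridin-3-yl)octyl]-1-[12-(pyridin-3-yl)dodecyl]hexahydro-1H-cyclopenta[c]isoxazol-3-ol
Product: 24 (3S,3aS,6aR)-3-[8-(pyridin-3-yl)octyl]-1-[12-(pyridin-3-yl)dodecyl]hexahydro-1H-cyclopenta[c]isoxazole, via oxocarbenium ion 23 (not isolated)
Conditions: Et3SiH (10 equiv), BF3·OEt2 (5 equiv), CH2Cl2, −78 → −10 °C; aq NaHCO3
Reagents that add atoms: none
Why: Proposed new method: BF3 ionises the tertiary C3–OH to the N-oxy-substituted oxocarbenium ion 23 and Et3SiH delivers hydride to C3 on the convex face of the cis-fused bicycle (the face of H3a and H6a), which places H3 cis to H3a and the octyl chain on the concave face (3S); silane reduction is not known on isoxazolidin-5-ol hemiketals, and the closest known reaction types are the Et3SiH/BF3·OEt2 reduction of lactols and hemiketals to cyclic ethers used for C-glycosides and the Vorbrüggen-type substitution of 5-acyloxyisoxazolidines, which shows that such cations form next to an N-alkyl nitrogen; excess Lewis acid is used because both pyridines and N1 bind it.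

## Compound list

1 | 5-chloropent-1-ene | C=CCCCCl | starting material
2 | acrylic acid | C=CC(=O)O | starting material
3 | (E)-6-chlorohex-2-enoic acid | OC(=O)/C=C/CCCCl | intermediate
4 | 3,5-dimethylpyrazole | Cc1cc(C)n[nH]1 | starting material
5 | (E)-6-chloro-1-(3,5-dimethyl-1H-pyrazol-1-yl)hex-2-en-1-one | ClCCC/C=C/C(=O)n1nc(C)cc1C | intermediate
6 | dodec-11-en-1-ol | C=CCCCCCCCCCCO | starting material
7 | 3-bromopyridine | Brc1cccnc1 | starting material
8 | 9-{12-[(9-borabicyclo[3.3.1]nonan-9-yl)oxy]dodecyl}-9-borabicyclo[3.3.1]nonane | B1(CCCCCCCCCCCCOB2C3CCCC2CCC3)C2CCCC1CCC2 | intermediate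
9 | 12-(pyridin-3-yl)dodecan-1-ol | OCCCCCCCCCCCCc1cccnc1 | intermediate
10 | tert-butyl N-[(tert-butoxycarbonyl)oxy]carbamate | CC(C)(C)OC(=O)NOC(=O)OC(C)(C)C | starting material
11 | tert-butyl N-[(tert-butoxycarbonyl)oxy]-N-[12-(pyridin-3-yl)dodecyl]carbamate | CC(C)(C)OC(=O)N(CCCCCCCCCCCCc1cccnc1)OC(=O)OC(C)(C)C | intermediate
12 | N-[12-(pyridin-3-yl)dodecyl]hydroxylamine | ONCCCCCCCCCCCCc1cccnc1 | intermediate
13 | (3R)-6-chloro-1-(3,5-dimethyl-1H-pyrazol-1-yl)-3-{hydroxy[12-(pyridin-3-yl)dodecyl]amino}hexan-1-one | ClCCC[C@H](CC(=O)n1nc(C)cc1C)N(O)CCCCCCCCCCCCc1cccnc1 | intermediate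
14 | (3R)-3-(3-chloropropyl)-2-[12-(pyridin-3-yl)dodecyl]isoxazolidin-5-one | ClCCC[C@@H]1CC(=O)ON1CCCCCCCCCCCCc1cccnc1 | intermediate
15 | lithium enolate of 14 | ClCCC[C@@H]1C=C([O-])ON1CCCCCCCCCCCCc1cccnc1.[Li+] | intermediate
16 | (3aS,6aR)-1-[12-(pyridin-3-yl)dodecyl]hexahydro-3H-cyclopenta[c]isoxazol-3-one (cis-fused) | c1cncc(CCCCCCCCCCCCN2OC(=O)[C@H]3CCC[C@H]32)c1 | intermediate
17 | 8-chlorooct-1-ene | C=CCCCCCCCl | starting material
18 | 9-(8-chlorooctyl)-9-borabicyclo[3.3.1]nonane | ClCCCCCCCCB1C2CCCC1CCC2 | intermediate
19 | 3-(8-chlorooctyl)pyridine | ClCCCCCCCCc1cccnc1 | intermediate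
20 | [8-(pyridin-3-yl)octyl]magnesium chloride | Cl[Mg]CCCCCCCCc1cccnc1 | intermediate
21 | (1S,2R)-2-{(chloromagnesiooxy)[12-(pyridin-3-yl)dodecyl]amino}-N-methoxy-N-methylcyclopentane-1-carboxamide | c1cncc(CCCCCCCCCCCCN(O[Mg]Cl)[C@@H]2CCC[C@@H]2C(=O)N(C)OC)c1 | intermediate
22 | (3aS,6aR)-3-[8-(pyridin-3-yl)octyl]-1-[12-(pyridin-3-yl)dodecyl]hexahydro-1H-cyclopenta[c]isoxazol-3-ol, C3 undefined | c1cncc(CCCCCCCCCCCCN2OC(O)(CCCCCCCCc3cccnc3)[C@H]3CCC[C@H]32)c1 | intermediate
23 | (3aS,6aR)-oxocarbenium ion from 22, positive charge shared by O2 and C3 | c1cncc(CCCCCCCCCCCCN2[O+]=C(CCCCCCCCc3cccnc3)[C@H]3CCC[C@H]32)c1 | intermediate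
24 | (3S,3aS,6aR)-3-[8-(pyridin-3-yl)octyl]-1-[12-(pyridin-3-yl)dodecyl]hexahydro-1H-cyclopenta[c]isoxazole; H3, H3a and H6a on one face | c1cncc(CCCCCCCCCCCCN2O[C@@H](CCCCCCCCc3cccnc3)[C@H]3CCC[C@H]32)c1 | target

## Step count

- Total step count: 10.
- Longest linear sequence: 7 steps (3, 4, 5, 6, 7, 9, 10, from dodec-11-en-1-ol).

## Steps most likely to fail

**Step 10 (Proposed new method).**
- Ionisation of the hemiketal may be held back by Lewis acid binding at N1 and at the pyridines.
- The ring may open to the keto-hydroxylamine and lose the hydroxylamine by retro-aza-Michael cleavage.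
- Hydride transfer may show poor facial selectivity.

The fallback uses known chemistry, sets out from 22 and comes back at 24. It forms the O2–C3 bond by displacement instead of reducing a cation.
- TBSCl and imidazole in DMF should trap the open tautomer at the hydroxylamine oxygen as the silyloxyamino ketone F1.
- LiBH(s-Bu)3 in THF at −78 °C should reduce it under Felkin–Anh control, with the nitrogen-bearing C6a as the large group, to the (1R)-carbinol F2.
- MsCl and Et3N should give the mesylate F3.
- Bu4NF in THF then unmasks the aminoxide, which displaces the mesylate in a 5-exo-tet Williamson-type closure with inversion, giving the 3S configuration of 24.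

**Step 7 (key step).** On warming, fragmentation of the enolate may outrun the slow displacement of the primary chloride. The fragmentation paths are ketene-type loss of the tethered aminoxide and beta-elimination of nitrogen.

The fallback keeps the same bond and ring closure but adds an activating group. It sets out from 14 and comes back at 16.
- The enolate is made at −78 °C with LiN(SiMe3)2 (2.2 equiv) and acylated at once with Boc2O to the 4-tert-butoxycarbonyl isoxazolidinone F4.
- Its stabilised anion (Cs2CO3, cat. NaI, MeCN, 40 °C) should close the cyclopentane to the cis-fused angular ester F5.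
- TFA in CH2Cl2 gives the angular acid F6.
- Heating in toluene at 90 °C should cause decarboxylation, and protonation of the enol can only give the cis-fused 16.

**Step 6.** Binding of the pyridine of 12 to the magnesium centre may change the geometry of the chiral complex and erode the facial selectivity.

The fallback replaces asymmetric induction by resolution. It sets out from 5 and 12 and comes back at 14.
- The two components are combined in CH2Cl2 at rt without any Lewis acid to give the racemic isoxazolidinone F7.
- This is separated by preparative supercritical-fluid chromatography on an amylose tris(3,5-dimethylphenylcarbamate) phase into 14 and the (3S)-antipode F8, which is set aside.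

## Further compounds

F1 | step 10 | 1-[(1S,2R)-2-{(tert-butyldimethylsilyloxy)[12-(pyridin-3-yl)dodecyl]amino}cyclopentyl]-9-(pyridin-3-yl)nonan-1-one | c1cncc(CCCCCCCCCCCCN(O[Si](C)(C)C(C)(C)C)[C@@H]2CCC[C@@H]2C(=O)CCCCCCCCc2cccnc2)c1
F2 | step 10 | (1R)-1-[(1S,2R)-2-{(tert-butyldimethylsilyloxy)[12-(pyridin-3-yl)dodecyl]amino}cyclopentyl]-9-(pyridin-3-yl)nonan-1-ol | c1cncc(CCCCCCCCCCCCN(O[Si](C)(C)C(C)(C)C)[C@@H]2CCC[C@@H]2[C@H](O)CCCCCCCCc2cccnc2)c1
F3 | step 10 | (1R)-1-[(1S,2R)-2-{(tert-butyldimethylsilyloxy)[12-(pyridin-3-yl)dodecyl]amino}cyclopentyl]-9-(pyridin-3-yl)nonyl methanesulfonate | c1cncc(CCCCCCCCCCCCN(O[Si](C)(C)C(C)(C)C)[C@@H]2CCC[C@@H]2[C@H](OS(C)(=O)=O)CCCCCCCCc2cccnc2)c1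
F4 | step 7 | tert-butyl (3R)-3-(3-chloropropyl)-5-oxo-2-[12-(pyridin-3-yl)dodecyl]isoxazolidine-4-carboxylate, C4 undefined | ClCCC[C@@H]1C(C(=O)OC(C)(C)C)C(=O)ON1CCCCCCCCCCCCc1cccnc1
F5 | step 7 | tert-butyl (3aS,6aR)-3-oxo-1-[12-(pyridin-3-yl)dodecyl]tetrahydro-1H-cyclopenta[c]isoxazole-3a(4H)-carboxylate | c1cncc(CCCCCCCCCCCCN2OC(=O)[C@@]3(C(=O)OC(C)(C)C)CCC[C@H]32)c1
F6 | step 7 | (3aS,6aR)-3-oxo-1-[12-(pyridin-3-yl)dodecyl]tetrahydro-1H-cyclopenta[c]isoxazole-3a(4H)-carboxylic acid | c1cncc(CCCCCCCCCCCCN2OC(=O)[C@@]3(C(=O)O)CCC[C@H]32)c1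
F7 | step 6 | racemic 3-(3-chloropropyl)-2-[12-(pyridin-3-yl)dodecyl]isoxazolidin-5-one | ClCCCC1CC(=O)ON1CCCCCCCCCCCCc1cccnc1
F8 | step 6 | (3S)-3-(3-chloropropyl)-2-[12-(pyridin-3-yl)dodecyl]isoxazolidin-5-one | ClCCC[C@H]1CC(=O)ON1CCCCCCCCCCCCc1cccnc1
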